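**Retrosynthetic overview**

- The plan rests on the C3(sp3)–C4(sp2) bond of the ten-membered carbocycle. C4 belongs to the Z-trisubstituted C4=C5 alkene and C3 lies two carbons from the Z C1=C10 alkene, so C3 can be a borane made from a terminal C2=C3 vinyl group and C4 an alkenyl iodide.
- The open-chain precursor 28 (Z-diene at one end, Z-alkenyl iodide at the other) carries the O8 aroyl ester; the ester is put on after the diene is unveiled by lactol methylenation.
- The C1=C10 geometry is fixed by a temporary 4-methyl-5,6-dihydropyran-2-one ring, closed by metathesis of the C8 acrylate with a 2-methylallyl group; C8 comes from reagent-controlled allylboration of the C8 aldehyde.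
- C6 and C7 come from an Evans syn aldol of the isovaleryl imide with (Z)-3-iodobut-2-enal, whose geometry (C4=C5) comes from hydroalumination–iodination of but-2-yn-1-ol.
- Ring order: the temporary lactone ring is formed in step 10 and opened in step 12; the only ring of the target, the ten-membered carbocycle, is closed in step 15.

Key step: step 15

Remark: ring carbons are numbered C1–C10 in the germacrane manner (methyls on C4 and C10, OH on C6, isopropyl on C7, aroyloxy on C8); 2-methylallylmagnesium chloride and (+)-Ipc2BOMe are taken as commercial.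

**Route**

Step 1
Reactants: 1 but-2-yn-1-ol
Product: 3 (Z)-3-iodobut-2-en-1-ol, via cyclic alkenylalanate 2 (not isolated)
Conditions: NaAlH2(OCH2CH2OMe)2, THF, 0 °C → rt; EtOAc quench; then I2, THF, −78 °C
Reagents that add atoms: iodine, I2, SMILES II
Why: Alkoxide-directed trans-hydroalumination of the propargylic alcohol puts aluminium on C3 syn to the CH2O arm (five-membered alanate 2), and iododealumination with retention should give the Z iodide, which fixes the later C4=C5 geometry.

Step 2
Reactants: 3 (Z)-3-iodobut-2-en-1-ol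
Product: 4 (Z)-3-iodobut-2-enal
Conditions: MnO2, CH2Cl2, rt
Reagents that add atoms: none
Why: Allylic oxidation with MnO2 is neutral and heterogeneous, so the Z geometry and the C–I bond should survive.

Step 3
Reactants: 5 (S)-4-benzyl-1,3-oxazolidin-2-one; 6 3-methylbutanoyl chloride
Product: 7 (S)-4-benzyl-3-(3-methylbutanoyl)-1,3-oxazolidin-2-one
Conditions: n-BuLi, THF, −78 °C; then 6, −78 → 0 °C
Reagents that add atoms: none
Why: N-acylation of the lithiated oxazolidinone by the acid chloride is the standard entry to the Evans imide.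

Step 4
Reactants: 7 (S)-4-benzyl-3-(3-methylbutanoyl)-1,3-oxazolidin-2-one; 4 (Z)-3-iodobut-2-enal
Product: 9 (4S)-4-benzyl-3-[(2S,3S,4Z)-3-hydroxy-5-iodo-2-(propan-2-yl)hex-4-enoyl]-1,3-oxazolidin-2-one, via boron enolate 8 (not isolated)
Conditions: Bu2BOTf, Et3N, CH2Cl2, 0 °C; then 4, −78 → 0 °C; pH 7 buffer, MeOH, H2O2, 0 °C
Reagents that add atoms: none
Why: Evans syn aldol in which the Z(O) dibutylboron enolate 8 reacts through a chair Zimmerman–Traxler transition state on the face away from the benzyl group, setting C7 and C6 syn with the absolute sense given by the (S)-auxiliary.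

Step 5
Reactants: 9 aldol adduct
Product: 10 (4S)-4-benzyl-3-[(2S,3S,4Z)-3-[(tert-butyldimethylsilyl)oxy]-5-iodo-2-(propan-2-yl)hex-4-enoyl]-1,3-oxazolidin-2-one
Conditions: TBSOTf, 2,6-lutidine, CH2Cl2, −78 → 0 °C
Reagents that add atoms: tert-butyldimethylsilyl trifluoromethanesulfonate, CC(C)(C)[Si](C)(C)OS(=O)(=O)C(F)(F)F
Why: Silyl triflate with a hindered pyridine base silylates the crowded secondary allylic alcohol without retro-aldol cleavage.

Step 6
Reactants: 10 silylated imide
Product: 11 (2R,3S,4Z)-3-[(tert-butyldimethylsilyl)oxy]-5-iodo-2-(propan-2-yl)hex-4-en-1-ol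
Conditions: LiBH4, MeOH (1 equiv), THF, 0 °C → rt
Reagents that add atoms: none
Why: Reductive cleavage of the imide at the exocyclic carbonyl by LiBH4/MeOH should give the primary alcohol and release the auxiliary while leaving the alkenyl iodide and silyl ether alone.

Step 7
Reactants: 11 primary alcohol
Product: 12 (2S,3S,4Z)-3-[(tert-butyldimethylsilyl)oxy]-5-iodo-2-(propan-2-yl)hex-4-enal
Conditions: Dess–Martin periodinane, NaHCO3, CH2Cl2, 0 °C → rt
Reagents that add atoms: none
Why: Buffered Dess–Martin oxidation is non-basic, so the α-stereocentre C7 should not epimerise and the β-silyloxy group should not eliminate.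

Step 8
Reactants: 12 C8 aldehyde; 13 2-methylallylmagnesium chloride
Product: 15 (4R,5R,6S,7Z)-6-[(tert-butyldimethylsilyl)oxy]-8-iodo-2-methyl-5-(propan-2-yl)nona-1,7-dien-4-ol, via B-methallyl diisopinocampheylborane 14 (not isolated)
Conditions: (+)-Ipc2BOMe [from (−)-α-pinene], 13, Et2O, −78 °C → rt; then 12, −78 °C; NaOH, H2O2, 0 °C → rt
Reagents that add atoms: none
Why: Brown allylboration, in which the 2-methylallyl group is delivered through a chair six-membered transition state and the isopinocampheyl groups from (−)-α-pinene direct it to the Re face of the aldehyde, setting C8 (R) by reagent control over the bias of the adjacent C7 centre.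

Step 9
Reactants: 15 homoallylic alcohol; 16 acryloyl chloride
Product: 17 (4R,5R,6S,7Z)-6-[(tert-butyldimethylsilyl)oxy]-8-iodo-2-methyl-5-(propan-2-yl)nona-1,7-dien-4-yl prop-2-enoate
Conditions: Et3N, DMAP (cat.), CH2Cl2, −20 → 0 °C
Reagents that add atoms: none
Why: DMAP-catalysed acylation of the secondary alcohol by the acid chloride does not break the C8–O bond, so the configuration is kept.

Step 10
Reactants: 17 acrylate
Product: 18 (6R)-6-[(3R,4S,5Z)-4-[(tert-butyldimethylsilyl)oxy]-6-iodo-2-methylhept-5-en-3-yl]-4-methyl-5,6-dihydro-2H-pyran-2-one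
Conditions: second-generation Grubbs catalyst RuCl2(=CHPh)(H2IMes)(PCy3) (5–10 mol%), CH2Cl2, 40 °C, 5 mM
Reagents that add atoms: none
Why: Ring-closing metathesis of the acrylate with the 1,1-disubstituted alkene closes the six-membered lactone, whose endocyclic trisubstituted alkene forces C9 and C2 cis on C10=C1, while the hindered, electron-poor iodoalkene should not engage the ruthenium carbene.

Step 11
Reactants: 18 unsaturated lactone
Product: 19 (6R)-6-[(3R,4S,5Z)-4-[(tert-butyldimethylsilyl)oxy]-6-iodo-2-methylhept-5-en-3-yl]-4-methyl-5,6-dihydro-2H-pyran-2-ol (anomeric mixture)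
Conditions: i-Bu2AlH (1.2 equiv), CH2Cl2, −78 °C; aqueous potassium sodium tartrate
Reagents that add atoms: none
Why: At −78 °C the 1,2-reduction of the lactone by i-Bu2AlH stops at the aluminium hemiacetal, which gives the lactol on work-up.

Step 12
Reactants: 19 lactol; 20 methyltriphenylphosphonium bromide
Product: 23 (3Z,6R,7R,8S,9Z)-8-[(tert-butyldimethylsilyl)oxy]-10-iodo-4-methyl-7-(propan-2-yl)undeca-1,3,9-trien-6-ol, via ylide 21 (not isolated), via open-chain hydroxy enal 22 (not isolated)
Conditions: 20 (3.3 equiv), n-BuLi (3.0 equiv), THF, 0 °C; then 19, 0 °C → rt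
Reagents that add atoms: none
Why: Wittig methylenation of the lactol through its open-chain hydroxy enal 22, which is trapped by excess ylide as it forms so that the Z geometry inherited from the ring is kept, with a lithium counter-ion and low temperature chosen to disfavour O6-to-O8 silyl transfer.

Step 13
Reactants: 24 4-hydroxybenzoic acid
Product: 26 4-[(triisopropylsilyl)oxy]benzoic acid, via silyl ester 25 (not isolated)
Conditions: TIPSCl (2.3 equiv), imidazole, DMF, rt; then AcOH, THF, H2O, rt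
Reagents that add atoms: triisopropylsilyl chloride, CC(C)[Si](Cl)(C(C)C)C(C)C
Why: Double silylation followed by selective hydrolysis of the much more labile silyl ester should leave the aryl silyl ether in place.

Step 14
Reactants: 23 dienol; 26 4-[(triisopropylsilyl)oxy]benzoic acid
Product: 28 (3Z,6R,7R,8S,9Z)-8-[(tert-butyldimethylsilyl)oxy]-10-iodo-4-methyl-7-(propan-2-yl)undeca-1,3,9-trien-6-yl 4-[(triisopropylsilyl)oxy]benzoate, via mixed anhydride 27 (not isolated)
Conditions: 26, 2,4,6-Cl3C6H2COCl, Et3N, THF, rt; then 23, DMAP, toluene, rt → 40 °C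
Reagents that add atoms: none
Why: Yamaguchi esterification, in which DMAP attacks the less hindered aroyl carbonyl of mixed anhydride 27 and the acylpyridinium acylates the hindered C8 alcohol with retention, since the C8–O bond is not broken.

Step 15
Reactants: 28 open-chain diene/alkenyl iodide
Product: 30 (1R,3Z,7Z,9R,10R)-9-[(tert-butyldimethylsilyl)oxy]-3,7-dimethyl-10-(propan-2-yl)cyclodeca-3,7-dien-1-yl 4-[(triisopropylsilyl)oxy]benzoate, via C3 alkyl-9-BBN borane 29 (not isolated)
Conditions: 9-BBN-H dimer, THF, 0 °C → rt; then syringe-pump addition over 10 h to PdCl2(dppf) (20 mol%), AsPh3 (40 mol%), Cs2CO3, H2O, DMF/THF, 50 °C, final 1 mM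
Reagents that add atoms: none
Why: 9-BBN-H adds to the monosubstituted C2=C3 end of the diene with boron on C3, giving 29, while the trisubstituted C1=C10 and C4=C5 alkenes and the ester are left alone. Zerovalent palladium generated from PdCl2(dppf) inserts into the C4–I bond, the base-activated borane transfers C3 to the divalent alkenylpalladium iodide, and reductive elimination forms C3–C4 with retention of the Z geometry at C4=C5. This is an intramolecular B-alkyl Suzuki–Miyaura coupling, and the closest known reaction type is the macrocyclising coupling of an alkyl-9-BBN with a Z-alkenyl iodide. The ten-membered carbocycle closes by reductive elimination from an eleven-membered alkyl(alkenyl)palladacycle, and the two Z alkenes already in the chain should help the ends meet. No stereocentre is formed, and C6, C7 and C8 are not touched. The step needs hydroboration at the terminal alkene only, secured by the steric demand of 9-BBN, and ring closure over oligomerisation, secured by slow addition at high dilution and by the wide bite angle of dppf, which speeds reductive elimination over β-hydride elimination.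

Step 16
Reactants: 30 bis-silylated macrocycle
Product: 31 (1R,3Z,7Z,9R,10S)-9-hydroxy-3,7-dimethyl-10-(propan-2-yl)cyclodeca-3,7-dien-1-yl 4-hydroxybenzoate (CNP0249141.4)
Conditions: HF·pyridine, pyridine, THF, 0 °C → rt
Reagents that add atoms: none
Why: Buffered fluoride desilylation should cleave both the alkyl TBS ether and the aryl TIPS ether without basic conditions that could move the aroyl group from O8 to O6 and without acid strong enough to ionise the allylic C6 carbinol.

**Compound list**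

1 | but-2-yn-1-ol | CC#CCO | starting material
2 | sodium 2,2-bis(2-methoxyethoxy)-3-methyl-2,5-dihydro-1,2-oxaaluminol-2-ide (cyclic alkenylalanate) | [Na+].CC1=CCO[Al-]1(OCCOC)OCCOC | intermediate
3 | (Z)-3-iodobut-2-en-1-ol | OC/C=C(C)\I | intermediate
4 | (Z)-3-iodobut-2-enal | O=C/C=C(C)\I | intermediate
5 | (S)-4-benzyl-1,3-oxazolidin-2-one | O=C1N[C@@H](Cc2ccccc2)CO1 | starting material
6 | 3-methylbutanoyl chloride (isovaleryl chloride) | CC(C)CC(Cl)=O | starting material
7 | (S)-4-benzyl-3-(3-methylbutanoyl)-1,3-oxazolidin-2-one | CC(C)CC(=O)N1[C@@H](Cc2ccccc2)COC1=O | intermediate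
8 | Z(O) dibutylboron enolate of 7 | CCCCB(CCCC)O/C(=C\C(C)C)N1[C@@H](Cc2ccccc2)COC1=O | intermediate
9 | (4S)-4-benzyl-3-[(2S,3S,4Z)-3-hydroxy-5-iodo-2-(propan-2-yl)hex-4-enoyl]-1,3-oxazolidin-2-one | O=C([C@@H](C(C)C)[C@H](O)/C=C(C)\I)N1[C@@H](Cc2ccccc2)COC1=O | intermediate
10 | (4S)-4-benzyl-3-[(2S,3S,4Z)-3-[(tert-butyldimethylsilyl)oxy]-5-iodo-2-(propan-2-yl)hex-4-enoyl]-1,3-oxazolidin-2-one | O=C([C@@H](C(C)C)[C@H](O[Si](C)(C)C(C)(C)C)/C=C(C)\I)N1[C@@H](Cc2ccccc2)COC1=O | intermediate
11 | (2R,3S,4Z)-3-[(tert-butyldimethylsilyl)oxy]-5-iodo-2-(propan-2-yl)hex-4-en-1-ol | OC[C@@H](C(C)C)[C@H](O[Si](C)(C)C(C)(C)C)/C=C(C)\I | intermediate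
12 | (2S,3S,4Z)-3-[(tert-butyldimethylsilyl)oxy]-5-iodo-2-(propan-2-yl)hex-4-enal | O=C[C@@H](C(C)C)[C@H](O[Si](C)(C)C(C)(C)C)/C=C(C)\I | intermediate
13 | 2-methylallylmagnesium chloride | C=C(C)C[Mg]Cl | starting material
14 | B-(2-methylallyl)diisopinocampheylborane derived from (−)-α-pinene | C=C(C)CB([C@H]1C[C@H]2C[C@@H]([C@@H]1C)C2(C)C)[C@H]1C[C@H]2C[C@@H]([C@@H]1C)C2(C)C | intermediate
15 | (4R,5R,6S,7Z)-6-[(tert-butyldimethylsilyl)oxy]-8-iodo-2-methyl-5-(propan-2-yl)nona-1,7-dien-4-ol | C=C(C)C[C@@H](O)[C@@H](C(C)C)[C@H](O[Si](C)(C)C(C)(C)C)/C=C(C)\I | intermediate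
16 | acryloyl chloride | C=CC(Cl)=O | starting material
17 | (4R,5R,6S,7Z)-6-[(tert-butyldimethylsilyl)oxy]-8-iodo-2-methyl-5-(propan-2-yl)nona-1,7-dien-4-yl prop-2-enoate | C=C(C)C[C@@H](OC(=O)C=C)[C@@H](C(C)C)[C@H](O[Si](C)(C)C(C)(C)C)/C=C(C)\I | intermediate
18 | (6R)-6-[(3R,4S,5Z)-4-[(tert-butyldimethylsilyl)oxy]-6-iodo-2-methylhept-5-en-3-yl]-4-methyl-5,6-dihydro-2H-pyran-2-one | CC1=CC(=O)O[C@H](C1)[C@@H](C(C)C)[C@H](O[Si](C)(C)C(C)(C)C)/C=C(C)\I | intermediate
19 | (6R)-6-[(3R,4S,5Z)-4-[(tert-butyldimethylsilyl)oxy]-6-iodo-2-methylhept-5-en-3-yl]-4-methyl-5,6-dihydro-2H-pyran-2-ol (anomeric mixture) | CC1=CC(O)O[C@H](C1)[C@@H](C(C)C)[C@H](O[Si](C)(C)C(C)(C)C)/C=C(C)\I | intermediate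
20 | methyltriphenylphosphonium bromide | C[P+](c1ccccc1)(c1ccccc1)c1ccccc1.[Br-] | starting material
21 | methylenetriphenylphosphorane | C=P(c1ccccc1)(c1ccccc1)c1ccccc1 | intermediate
22 | (2Z,5R,6R,7S,8Z)-7-[(tert-butyldimethylsilyl)oxy]-5-hydroxy-9-iodo-3-methyl-6-(propan-2-yl)deca-2,8-dienal | O=C/C=C(C)\C[C@@H](O)[C@@H](C(C)C)[C@H](O[Si](C)(C)C(C)(C)C)/C=C(C)\I | intermediate
23 | (3Z,6R,7R,8S,9Z)-8-[(tert-butyldimethylsilyl)oxy]-10-iodo-4-methyl-7-(propan-2-yl)undeca-1,3,9-trien-6-ol | C=C/C=C(C)\C[C@@H](O)[C@@H](C(C)C)[C@H](O[Si](C)(C)C(C)(C)C)/C=C(C)\I | intermediate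
24 | 4-hydroxybenzoic acid | OC(=O)c1ccc(O)cc1 | starting material
25 | triisopropylsilyl 4-[(triisopropylsilyl)oxy]benzoate | CC(C)[Si](OC(=O)c1ccc(O[Si](C(C)C)(C(C)C)C(C)C)cc1)(C(C)C)C(C)C | intermediate
26 | 4-[(triisopropylsilyl)oxy]benzoic acid | OC(=O)c1ccc(O[Si](C(C)C)(C(C)C)C(C)C)cc1 | intermediate
27 | 4-[(triisopropylsilyl)oxy]benzoic 2,4,6-trichlorobenzoic anhydride | O=C(OC(=O)c1c(Cl)cc(Cl)cc1Cl)c1ccc(O[Si](C(C)C)(C(C)C)C(C)C)cc1 | intermediate
28 | (3Z,6R,7R,8S,9Z)-8-[(tert-butyldimethylsilyl)oxy]-10-iodo-4-methyl-7-(propan-2-yl)undeca-1,3,9-trien-6-yl 4-[(triisopropylsilyl)oxy]benzoate | C=C/C=C(C)\C[C@@H](OC(=O)c1ccc(O[Si](C(C)C)(C(C)C)C(C)C)cc1)[C@@H](C(C)C)[C@H](O[Si](C)(C)C(C)(C)C)/C=C(C)\I | intermediate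
29 | (3Z,6R,7R,8S,9Z)-1-(9-borabicyclo[3.3.1]nonan-9-yl)-8-[(tert-butyldimethylsilyl)oxy]-10-iodo-4-methyl-7-(propan-2-yl)undeca-3,9-dien-6-yl 4-[(triisopropylsilyl)oxy]benzoate | C1CCC2CCCC1B2CC/C=C(C)\C[C@@H](OC(=O)c1ccc(O[Si](C(C)C)(C(C)C)C(C)C)cc1)[C@@H](C(C)C)[C@H](O[Si](C)(C)C(C)(C)C)/C=C(C)\I | intermediate
30 | (1R,3Z,7Z,9R,10R)-9-[(tert-butyldimethylsilyl)oxy]-3,7-dimethyl-10-(propan-2-yl)cyclodeca-3,7-dien-1-yl 4-[(triisopropylsilyl)oxy]benzoate | C/C1=C/[C@@H](O[Si](C)(C)C(C)(C)C)[C@H](C(C)C)[C@H](OC(=O)c2ccc(O[Si](C(C)C)(C(C)C)C(C)C)cc2)C/C(C)=C\CC1 | intermediate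
31 | (1R,3Z,7Z,9R,10S)-9-hydroxy-3,7-dimethyl-10-(propan-2-yl)cyclodeca-3,7-dien-1-yl 4-hydroxybenzoate | C/C1=C/[C@@H](O)[C@H](C(C)C)[C@H](OC(=O)c2ccc(O)cc2)C/C(C)=C\CC1 | target

**Step count and risks**

Total steps: 16. Longest linear sequence: 14 steps (steps 1, 2, 4–12, 14–16, from but-2-yn-1-ol).

Steps most likely to fail:

1. Step 15 (macrocyclisation). The strained ten-membered ring may close too slowly, so that intermolecular coupling to oligomers, protodeboronation of the borane or β-hydride elimination at the alkylpalladium stage takes over. Loss of the aryl silyl ether under the aqueous carbonate would be harmless, since step 16 removes it anyway. Fallback, setting out from 29 and returning at 30: the borane would be oxidised (NaBO3·4H2O, THF/H2O) to the primary alcohol F1, which would be converted (I2, PPh3, imidazole) into the primary iodide F2. Zinc dust activated with 1,2-dibromoethane and Me3SiCl in THF at 30 °C inserts into the C(sp3)–I bond only and would give the alkylzinc iodide F3. Slow addition of F3 to Pd(PPh3)4 in THF at high dilution would form C3–C4 by an intramolecular Negishi coupling, under anhydrous and base-free conditions, to give 30.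

2. Step 12 (lactol methylenation). The open-chain Z-enal alkoxide may isomerise to the E-enal before it is olefinated, or the C8 alkoxide may take over the silyl group from O6. Fallback, setting out from 19 and returning at 23: Me3SiCH2MgCl with CeCl3 in THF at −78 → 0 °C would add 1,2 to the open form and give the β-hydroxysilane diol F4 (C2 epimers), in which the magnesium alkoxide is far less prone to silyl transfer. Peterson elimination under mild acid (AcOH buffered with NaOAc, or catalytic p-TsOH in THF at 0 °C) would then give 23.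

3. Step 6 (auxiliary removal). Hydride may attack the ring carbonyl of the oxazolidinone, because the α-isopropyl and β-silyloxy groups shield the exocyclic carbonyl, and the ring would then open instead of the acyl group being released. Fallback, setting out from 10 and returning at 12 (it replaces steps 6 and 7): LiSEt (EtSH, n-BuLi, THF, 0 °C) would displace the auxiliary and give the S-ethyl thioester F5, which i-Bu2AlH in CH2Cl2 at −78 °C would reduce directly to aldehyde 12.

**Further compounds**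

F1 | step 15 | (3Z,6R,7R,8S,9Z)-8-[(tert-butyldimethylsilyl)oxy]-1-hydroxy-10-iodo-4-methyl-7-(propan-2-yl)undeca-3,9-dien-6-yl 4-[(triisopropylsilyl)oxy]benzoate | OCC/C=C(C)\C[C@@H](OC(=O)c1ccc(O[Si](C(C)C)(C(C)C)C(C)C)cc1)[C@@H](C(C)C)[C@H](O[Si](C)(C)C(C)(C)C)/C=C(C)\I
F2 | step 15 | (3Z,6R,7R,8S,9Z)-8-[(tert-butyldimethylsilyl)oxy]-1,10-diiodo-4-methyl-7-(propan-2-yl)undeca-3,9-dien-6-yl 4-[(triisopropylsilyl)oxy]benzoate | ICC/C=C(C)\C[C@@H](OC(=O)c1ccc(O[Si](C(C)C)(C(C)C)C(C)C)cc1)[C@@H](C(C)C)[C@H](O[Si](C)(C)C(C)(C)C)/C=C(C)\I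
F3 | step 15 | C3 alkylzinc iodide derived from F2 | I[Zn]CC/C=C(C)\C[C@@H](OC(=O)c1ccc(O[Si](C(C)C)(C(C)C)C(C)C)cc1)[C@@H](C(C)C)[C@H](O[Si](C)(C)C(C)(C)C)/C=C(C)\I
F4 | step 12 | (3Z,6R,7R,8S,9Z)-8-[(tert-butyldimethylsilyl)oxy]-10-iodo-4-methyl-7-(propan-2-yl)-1-(trimethylsilyl)undeca-3,9-diene-2,6-diol (C2 epimers) | C[Si](C)(C)CC(O)/C=C(C)\C[C@@H](O)[C@@H](C(C)C)[C@H](O[Si](C)(C)C(C)(C)C)/C=C(C)\I
F5 | step 6 | S-ethyl (2S,3S,4Z)-3-[(tert-butyldimethylsilyl)oxy]-5-iodo-2-(propan-2-yl)hex-4-enethioate | CCSC(=O)[C@@H](C(C)C)[C@H](O[Si](C)(C)C(C)(C)C)/C=C(C)\I
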